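**Plan**
Cuts: first the O–Si masks (the C4 ketone is carried as its silyl enol ether), then C3–C4 of ring C, then the O1–C2 ether bond, and last the side-chain C=C and the O-prenyl bond on ring B.
Feature: in ring C the C3–C4 bond lies between the O1-bearing stereocentre C2 and the aryl ketone carbon C4 on ring A. A vinyl group on C2 and the enol silyl ether of a C4 acetyl group can therefore be joined by metathesis, with C4 already at the ketone level.
Forward: the ring B aldehyde becomes a cinnamyl carbonate (five steps) and the ring A acetophenone becomes its bis-silyl ether (one step). Rings A and B are joined at O1–C2, the acetyl group is enol-silylated, ring C (the only ring built) closes, and fluoride unmasks everything.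
Stereochemistry: C2 (S), the only stereocentre, comes from ligand control in the iridium-catalysed allylic etherification and is only carried through the last three steps.

Key step: step 9

Abbreviations: TBS = tert-butyldimethylsilyl; prenyl = 3-methylbut-2-enyl; L = O,O′-(1,1′-binaphthalene-2,2′-diyl) N,N-bis(1-phenylethyl)phosphoramidite.
Assumption: for cinnamyl carbonates and oxygen nucleophiles, (Sa,Sc,Sc)-L is taken to give the (S)-ether. If the sense of induction proves to be the reverse, the equally accessible (Ra,Rc,Rc)-antipode is used and nothing else changes.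

**Route**

Step 1
Reactants: 1 3,4-dihydroxybenzaldehyde; 2 prenyl bromide (1-bromo-3-methylbut-2-ene)
Product: 3 3-hydroxy-4-(prenyloxy)benzaldehyde
Conditions: NaHCO3 (1.5 equiv), 2 (1.05 equiv), DMF, 40 °C
Reagents that add atoms: none
Why: Williamson ether synthesis under weak-base control: the 4-OH lies para to the formyl group and is the more acidic phenol, so bicarbonate ionises it preferentially and the allylic bromide alkylates that oxygen while the 3-OH stays free.

Step 2
Reactants: 3 3-hydroxy-4-(prenyloxy)benzaldehyde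
Product: 4 3-(tert-butyldimethylsilyloxy)-4-(prenyloxy)benzaldehyde
Conditions: TBSCl, imidazole, DMF, rt
Reagents that add atoms: tert-butyldimethylsilyl chloride (TBSCl), CC(C)(C)[Si](C)(C)Cl
Why: Imidazole-promoted O-silylation of a phenol, to which the aldehyde and the prenyl ether are inert, caps the last acidic proton of ring B with a group that fluoride removes at the end.

Step 3
Reactants: 4 3-(tert-butyldimethylsilyloxy)-4-(prenyloxy)benzaldehyde; 5 triethyl phosphonoacetate
Product: 7 ethyl (E)-3-[3-(tert-butyldimethylsilyloxy)-4-(prenyloxy)phenyl]prop-2-enoate, via sodium phosphonoacetate carbanion 6 (not isolated)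
Conditions: 5, NaH, THF, 0 °C; then 4, 0 °C → rt
Reagents that add atoms: sodium hydride, [Na+].[H-] (supplies the sodium of 6)
Why: Horner–Wadsworth–Emmons olefination of an aromatic aldehyde with a stabilised phosphonate carbanion, whose reversible addition funnels to the (E)-cinnamate, and pre-forming 6 keeps hydride base away from the aryl silyl ether.

Step 4
Reactants: 7 ethyl (E)-3-[3-(tert-butyldimethylsilyloxy)-4-(prenyloxy)phenyl]prop-2-enoate
Product: 8 (E)-3-[3-(tert-butyldimethylsilyloxy)-4-(prenyloxy)phenyl]prop-2-en-1-ol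
Conditions: i-Bu2AlH (2.3 equiv), CH2Cl2, −78 °C; aq. potassium sodium tartrate work-up
Reagents that add atoms: none
Why: 1,2-Reduction of an α,β-unsaturated ester by two hydride transfers from i-Bu2AlH at low temperature gives the allylic alcohol and leaves both alkenes, the ethers and the silyl group untouched.

Step 5
Reactants: 8 (E)-3-[3-(tert-butyldimethylsilyloxy)-4-(prenyloxy)phenyl]prop-2-en-1-ol
Product: 9 (E)-3-[3-(tert-butyldimethylsilyloxy)-4-(prenyloxy)phenyl]prop-2-enyl methyl carbonate
Conditions: ClCO2Me, pyridine, CH2Cl2, 0 °C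
Reagents that add atoms: methyl chloroformate, COC(=O)Cl
Why: O-Acylation of the primary allylic alcohol with a chloroformate under pyridine gives the linear allylic carbonate, the leaving group that the iridium catalyst ionises and that releases only CO2 and methoxide.

Step 6
Reactants: 10 2,4,6-trihydroxyacetophenone
Product: 11 1-[2-hydroxy-4,6-bis(tert-butyldimethylsilyloxy)phenyl]ethanone
Conditions: TBSCl (2.1 equiv), imidazole (2.5 equiv), DMF, 0 °C
Reagents that add atoms: tert-butyldimethylsilyl chloride (TBSCl), CC(C)(C)[Si](C)(C)Cl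
Why: Chemoselective O-silylation: the free 4-OH and one of the two equivalent ortho OH groups react, whereas the remaining ortho OH is tied up in a strong hydrogen bond to the acetyl oxygen and is left as the nucleophilic site for step 7.

Step 7
Reactants: 9 (E)-3-[3-(tert-butyldimethylsilyloxy)-4-(prenyloxy)phenyl]prop-2-enyl methyl carbonate; 11 1-[2-hydroxy-4,6-bis(tert-butyldimethylsilyloxy)phenyl]ethanone
Product: 13 1-{2-[(S)-1-[3-(tert-butyldimethylsilyloxy)-4-(prenyloxy)phenyl]prop-2-enyloxy]-4,6-bis(tert-butyldimethylsilyloxy)phenyl}ethanone, via lithium aryloxide 12 (not isolated)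
Conditions: 11 (1.2 equiv), LiN(SiMe3)2 (1.2 equiv), THF, 0 °C; then 9, [Ir(cod)Cl]2 (2 mol %), (Sa,Sc,Sc)-L (4 mol %; pre-activated with n-PrNH2, 50 °C, then evacuated), THF, rt
Reagents that add atoms: lithium bis(trimethylsilyl)amide, [Li+].C[Si](C)(C)[N-][Si](C)(C)C (supplies the lithium of 12)
Why: Iridium-catalysed asymmetric allylic etherification of a linear cinnamyl carbonate with an alkali-metal aryloxide: the cyclometallated iridium–phosphoramidite ionises 9 to an allyl complex that 12 attacks on the face opposite the metal at the aryl-bearing terminus, which gives the branched ether, and the chiral ligand decides which allyl face is bound and so sets C2 as (S).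

Step 8
Reactants: 13 1-{2-[(S)-1-[3-(tert-butyldimethylsilyloxy)-4-(prenyloxy)phenyl]prop-2-enyloxy]-4,6-bis(tert-butyldimethylsilyloxy)phenyl}ethanone
Product: 15 (S)-1-[3-(tert-butyldimethylsilyloxy)-4-(prenyloxy)phenyl]allyl 3,5-bis(tert-butyldimethylsilyloxy)-2-[1-(tert-butyldimethylsilyloxy)vinyl]phenyl ether, via potassium enolate 14 (not isolated)
Conditions: KN(SiMe3)2 (1.1 equiv), THF, −78 °C; then TBSCl (1.3 equiv), −78 → 0 °C; pH 7 buffer; Et3N-washed silica
Reagents that add atoms: potassium bis(trimethylsilyl)amide, [K+].C[Si](C)(C)[N-][Si](C)(C)C (supplies the potassium of 14); tert-butyldimethylsilyl chloride (TBSCl), CC(C)(C)[Si](C)(C)Cl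
Why: Silyl enol ether formation by kinetic deprotonation of the methyl ketone and O-silylation of the potassium enolate works without any Lewis acid that could ionise the benzylic and allylic O1–C2 bond, the amide base is too weak to remove the C2 proton, and a silyl shift from the neighbouring aryl silyl ether to the enolate oxygen would end in the same product.

Step 9
Reactants: 15 (S)-1-[3-(tert-butyldimethylsilyloxy)-4-(prenyloxy)phenyl]allyl 3,5-bis(tert-butyldimethylsilyloxy)-2-[1-(tert-butyldimethylsilyloxy)vinyl]phenyl ether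
Product: 16 (2S)-4,5,7-tris(tert-butyldimethylsilyloxy)-2-[3-(tert-butyldimethylsilyloxy)-4-(prenyloxy)phenyl]-2H-chromene
Conditions: RuCl2(PCy3)(H2IMes)(=CHPh) (second-generation Grubbs catalyst, 2 × 5 mol %), 1,4-benzoquinone (10 mol %), CH2Cl2 (2 mM), 40 °C, Ar sparge, dark; filtration through Et3N-washed silica
Reagents that add atoms: none
Why: This is a ring-closing olefin metathesis of an olefinic silyl enol ether: the ruthenium benzylidene first exchanges with the unhindered monosubstituted vinyl group on C2, the new alkylidene adds [2+2] across the 1,1-disubstituted enol ether with ruthenium on the CH2 terminus, and cycloreversion forms C3=C4 while Ru=CH2 carries the chain and ethylene escapes. The closest known reaction type is the silyl enol ether–ene ring-closing metathesis that converts N-allyl-2-(1-silyloxyvinyl)anilines into 4-silyloxy-1,2-dihydroquinolines and acyclic olefinic silyl enol ethers into cyclic ones with the same catalyst. Ring C closes as a six-membered ring through an intramolecular metallacyclobutane, giving an endocyclic C3=C4 bond, and the ortho placement of O1 and the C4 substituent on ring A holds the two alkenes within reach. No stereocentre is created; C2 is a spectator set in step 7, and neutral aprotic conditions at 40 °C in the dark spare the ionisable O1–C2 bond and avoid both aromatic Claisen rearrangement of 15 and electrocyclic opening of the 2H-chromene 16. The selectivity needed is ring closure over cross-metathesis or ethenolysis at the prenyl alkene and over double-bond migration in the allyl ether; the trisubstituted prenyl alkene reacts far more slowly and cannot reach the C2 alkylidene from its para position, high dilution with an argon sparge suppresses bimolecular events and removes ethylene, and 1,4-benzoquinone intercepts ruthenium hydrides.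

Step 10
Reactants: 16 (2S)-4,5,7-tris(tert-butyldimethylsilyloxy)-2-[3-(tert-butyldimethylsilyloxy)-4-(prenyloxy)phenyl]-2H-chromene
Product: 18 monotesone A, via tris-silyl flavanone 17 (not isolated)
Conditions: Et3N·3HF (10 equiv), THF, 0 °C → rt
Reagents that add atoms: none
Why: Fluoride-induced desilylation in a weakly acidic, non-basic medium: protodesilylation of the enol ether at C3 gives ketone 17 first, the three aryl silyl ethers follow, and because neither phenoxide nor enolate builds up, the retro-oxa-Michael opening of ring C that would racemise C2 is avoided while the acid-sensitive prenyl ether survives.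

**Compound list**
1 | 3,4-dihydroxybenzaldehyde | O=Cc1ccc(O)c(O)c1 | starting material
2 | prenyl bromide | CC(C)=CCBr | starting material
3 | 3-hydroxy-4-(prenyloxy)benzaldehyde | CC(C)=CCOc1ccc(C=O)cc1O | intermediate
4 | 3-(tert-butyldimethylsilyloxy)-4-(prenyloxy)benzaldehyde | CC(C)=CCOc1ccc(C=O)cc1O[Si](C)(C)C(C)(C)C | intermediate
5 | triethyl phosphonoacetate | CCOC(=O)CP(=O)(OCC)OCC | starting material
6 | sodium salt of the triethyl phosphonoacetate carbanion | [Na+].CCOC(=O)[CH-]P(=O)(OCC)OCC | intermediate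
7 | ethyl (E)-3-[3-(tert-butyldimethylsilyloxy)-4-(prenyloxy)phenyl]prop-2-enoate | CCOC(=O)/C=C/c1ccc(OCC=C(C)C)c(O[Si](C)(C)C(C)(C)C)c1 | intermediate
8 | (E)-3-[3-(tert-butyldimethylsilyloxy)-4-(prenyloxy)phenyl]prop-2-en-1-ol | OC/C=C/c1ccc(OCC=C(C)C)c(O[Si](C)(C)C(C)(C)C)c1 | intermediate
9 | (E)-3-[3-(tert-butyldimethylsilyloxy)-4-(prenyloxy)phenyl]prop-2-enyl methyl carbonate | COC(=O)OC/C=C/c1ccc(OCC=C(C)C)c(O[Si](C)(C)C(C)(C)C)c1 | intermediate
10 | 2,4,6-trihydroxyacetophenone | CC(=O)c1c(O)cc(O)cc1O | starting material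
11 | 1-[2-hydroxy-4,6-bis(tert-butyldimethylsilyloxy)phenyl]ethanone | CC(=O)c1c(O)cc(O[Si](C)(C)C(C)(C)C)cc1O[Si](C)(C)C(C)(C)C | intermediate
12 | lithium 2-acetyl-3,5-bis(tert-butyldimethylsilyloxy)phenoxide | [Li+].CC(=O)c1c([O-])cc(O[Si](C)(C)C(C)(C)C)cc1O[Si](C)(C)C(C)(C)C | intermediate
13 | 1-{2-[(S)-1-[3-(tert-butyldimethylsilyloxy)-4-(prenyloxy)phenyl]prop-2-enyloxy]-4,6-bis(tert-butyldimethylsilyloxy)phenyl}ethanone | CC(C)=CCOc1ccc([C@@H](Oc2cc(O[Si](C)(C)C(C)(C)C)cc(O[Si](C)(C)C(C)(C)C)c2C(C)=O)C=C)cc1O[Si](C)(C)C(C)(C)C | intermediate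
14 | potassium enolate of 13 | [K+].CC(C)=CCOc1ccc([C@@H](Oc2cc(O[Si](C)(C)C(C)(C)C)cc(O[Si](C)(C)C(C)(C)C)c2C(=C)[O-])C=C)cc1O[Si](C)(C)C(C)(C)C | intermediate
15 | (S)-1-[3-(tert-butyldimethylsilyloxy)-4-(prenyloxy)phenyl]allyl 3,5-bis(tert-butyldimethylsilyloxy)-2-[1-(tert-butyldimethylsilyloxy)vinyl]phenyl ether | CC(C)=CCOc1ccc([C@@H](Oc2cc(O[Si](C)(C)C(C)(C)C)cc(O[Si](C)(C)C(C)(C)C)c2C(=C)O[Si](C)(C)C(C)(C)C)C=C)cc1O[Si](C)(C)C(C)(C)C | intermediate
16 | (2S)-4,5,7-tris(tert-butyldimethylsilyloxy)-2-[3-(tert-butyldimethylsilyloxy)-4-(prenyloxy)phenyl]-2H-chromene | CC(C)=CCOc1ccc([C@@H]2C=C(O[Si](C)(C)C(C)(C)C)c3c(O[Si](C)(C)C(C)(C)C)cc(O[Si](C)(C)C(C)(C)C)cc3O2)cc1O[Si](C)(C)C(C)(C)C | intermediate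
17 | (2S)-5,7-bis(tert-butyldimethylsilyloxy)-2-[3-(tert-butyldimethylsilyloxy)-4-(prenyloxy)phenyl]chroman-4-one | CC(C)=CCOc1ccc([C@@H]2CC(=O)c3c(O[Si](C)(C)C(C)(C)C)cc(O[Si](C)(C)C(C)(C)C)cc3O2)cc1O[Si](C)(C)C(C)(C)C | intermediate
18 | monotesone A, (2S)-5,7-dihydroxy-2-[3-hydroxy-4-(prenyloxy)phenyl]chroman-4-one | CC(C)=CCOc1ccc([C@@H]2CC(=O)c3c(O)cc(O)cc3O2)cc1O | target

**Step count**
Total steps: 10. Longest linear sequence: 9 (steps 1–5, then 7–10).

**Steps most likely to fail**

Step 9 (ring-closing metathesis).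
- Ring closure may be slow or stall. The enol ether carbon is flanked by two ortho substituents of ring A, and the 4-O and 5-O silyl groups end up peri to each other.
- Long reaction times favour catalyst decay to hydride species and migration of the allyl double bond.
- Heating to compensate invites aromatic Claisen rearrangement or electrocyclic opening of the chromene, with loss of C2 integrity.

Fallback (sets out from 9, comes back at 17): ring C is closed at C4–C4a by an anionic acylation, and the terminal vinyl carbon is kept as C4 rather than lost as ethylene. Phloroglucinol is iodinated (I2, NaHCO3, aq. THF) to 2-iodobenzene-1,3,5-triol F1. Two equivalents of TBSCl with imidazole silylate the unhindered 5-OH and one of the two equivalent OH groups next to iodine, giving 2-iodo-3,5-bis(tert-butyldimethylsilyloxy)phenol F2. LiN(SiMe3)2 converts this into lithium 2-iodo-3,5-bis(tert-butyldimethylsilyloxy)phenoxide F3, which is coupled with 9 under the catalyst of step 7 to the (S)-1-arylallyl 2-iodoaryl ether F4. 9-Borabicyclo[3.3.1]nonane adds only to the monosubstituted vinyl group to give the B-alkyl-9-borabicyclononane F5, and NaBO3·4H2O oxidises it to the (S)-3-aryl-3-aryloxypropan-1-ol F6. TEMPO with PhI(OAc)2 in aqueous MeCN gives the (S)-3-aryl-3-aryloxypropanoic acid F7, and EDC with MeNHOMe·HCl gives the (S)-Weinreb amide F8. Iodine–lithium exchange with n-BuLi in THF at −78 °C, followed by attack of the aryllithium on the amide (Parham cyclisation), should give flavanone 17, which is desilylated as in step 10.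

Step 7 (allylic etherification).
- The chelated aryloxide may attack sluggishly or at the unsubstituted terminus.
- The catalyst may re-ionise the electron-rich branched ether, which erodes enantiopurity and lets the product drift to the linear isomer.
- Silyl groups may transfer between aryloxides or to the methoxide that is released.

Fallback (sets out from 4 and 11, comes back at 13): C2 is set by reagent-controlled carbonyl addition, and O1–C2 is made by SN2 inversion at a propargylic rather than an allylic carbinol. Trimethylsilylacetylene adds to 4 with Me2Zn and the ProPhenol antipode that gives (S)-1-[3-(tert-butyldimethylsilyloxy)-4-(prenyloxy)phenyl]-3-(trimethylsilyl)prop-2-yn-1-ol F9. A Mitsunobu reaction with phenol 11 (PPh3, DIAD, toluene, 0 °C) inverts the centre and gives the (R)-silylpropargyl aryl ether F10. Catalytic AgNO3 in aqueous acetone removes the C-silyl group without touching the aryl silyl ethers and gives the (S)-ethynyl aryl ether F11; the descriptor changes only through the CIP ranking. Semihydrogenation over Pd/CaCO3 poisoned with Pb(OAc)2, with quinoline, gives 13.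

Step 8 (enol silylation).
- Competing removal of the doubly activated C2 proton would lead to Wittig-type rearrangement.
- C-silylation may compete with O-silylation.
- The enol ether may hydrolyse, or the O1–C2 ether may ionise, during isolation.

Fallback (sets out from 11 and 9, comes back at 15): the order of events is reversed, so that the enol ether is in place before the labile ether exists. Two equivalents of LiN(SiMe3)2 in THF at −78 °C turn 11 into the dilithium aryloxide–enolate F12. One equivalent of TBSCl silylates the more reactive enolate oxygen; an O-to-O silyl shift would lead to the same, more stable aryloxide. This gives lithium 3,5-bis(tert-butyldimethylsilyloxy)-2-[1-(tert-butyldimethylsilyloxy)vinyl]phenoxide F13, which serves directly as the nucleophile toward 9 under the catalyst of step 7 and gives 15 in one operation.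

**Further compounds**
F1 | step 9 | 2-iodobenzene-1,3,5-triol | Oc1cc(O)c(I)c(O)c1
F2 | step 9 | 2-iodo-3,5-bis(tert-butyldimethylsilyloxy)phenol | Oc1cc(O[Si](C)(C)C(C)(C)C)cc(O[Si](C)(C)C(C)(C)C)c1I
F3 | step 9 | lithium 2-iodo-3,5-bis(tert-butyldimethylsilyloxy)phenoxide | [Li+].[O-]c1cc(O[Si](C)(C)C(C)(C)C)cc(O[Si](C)(C)C(C)(C)C)c1I
F4 | step 9 | (S)-1-[3-(tert-butyldimethylsilyloxy)-4-(prenyloxy)phenyl]allyl 2-iodo-3,5-bis(tert-butyldimethylsilyloxy)phenyl ether | CC(C)=CCOc1ccc([C@@H](Oc2cc(O[Si](C)(C)C(C)(C)C)cc(O[Si](C)(C)C(C)(C)C)c2I)C=C)cc1O[Si](C)(C)C(C)(C)C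
F5 | step 9 | 9-{(S)-3-[2-iodo-3,5-bis(tert-butyldimethylsilyloxy)phenoxy]-3-[3-(tert-butyldimethylsilyloxy)-4-(prenyloxy)phenyl]propyl}-9-borabicyclo[3.3.1]nonane | CC(C)=CCOc1ccc([C@@H](Oc2cc(O[Si](C)(C)C(C)(C)C)cc(O[Si](C)(C)C(C)(C)C)c2I)CCB2C3CCCC2CCC3)cc1O[Si](C)(C)C(C)(C)C
F6 | step 9 | (S)-3-[2-iodo-3,5-bis(tert-butyldimethylsilyloxy)phenoxy]-3-[3-(tert-butyldimethylsilyloxy)-4-(prenyloxy)phenyl]propan-1-ol | CC(C)=CCOc1ccc([C@@H](Oc2cc(O[Si](C)(C)C(C)(C)C)cc(O[Si](C)(C)C(C)(C)C)c2I)CCO)cc1O[Si](C)(C)C(C)(C)C
F7 | step 9 | (S)-3-[2-iodo-3,5-bis(tert-butyldimethylsilyloxy)phenoxy]-3-[3-(tert-butyldimethylsilyloxy)-4-(prenyloxy)phenyl]propanoic acid | CC(C)=CCOc1ccc([C@@H](Oc2cc(O[Si](C)(C)C(C)(C)C)cc(O[Si](C)(C)C(C)(C)C)c2I)CC(=O)O)cc1O[Si](C)(C)C(C)(C)C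
F8 | step 9 | (S)-3-[2-iodo-3,5-bis(tert-butyldimethylsilyloxy)phenoxy]-3-[3-(tert-butyldimethylsilyloxy)-4-(prenyloxy)phenyl]-N-methoxy-N-methylpropanamide | CC(C)=CCOc1ccc([C@@H](Oc2cc(O[Si](C)(C)C(C)(C)C)cc(O[Si](C)(C)C(C)(C)C)c2I)CC(=O)N(C)OC)cc1O[Si](C)(C)C(C)(C)C
F9 | step 7 | (S)-1-[3-(tert-butyldimethylsilyloxy)-4-(prenyloxy)phenyl]-3-(trimethylsilyl)prop-2-yn-1-ol | CC(C)=CCOc1ccc([C@H](O)C#C[Si](C)(C)C)cc1O[Si](C)(C)C(C)(C)C
F10 | step 7 | 1-{2-[(R)-1-[3-(tert-butyldimethylsilyloxy)-4-(prenyloxy)phenyl]-3-(trimethylsilyl)prop-2-ynyloxy]-4,6-bis(tert-butyldimethylsilyloxy)phenyl}ethanone | CC(C)=CCOc1ccc([C@@H](Oc2cc(O[Si](C)(C)C(C)(C)C)cc(O[Si](C)(C)C(C)(C)C)c2C(C)=O)C#C[Si](C)(C)C)cc1O[Si](C)(C)C(C)(C)C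
F11 | step 7 | 1-{2-[(S)-1-[3-(tert-butyldimethylsilyloxy)-4-(prenyloxy)phenyl]prop-2-ynyloxy]-4,6-bis(tert-butyldimethylsilyloxy)phenyl}ethanone | CC(C)=CCOc1ccc([C@@H](Oc2cc(O[Si](C)(C)C(C)(C)C)cc(O[Si](C)(C)C(C)(C)C)c2C(C)=O)C#C)cc1O[Si](C)(C)C(C)(C)C
F12 | step 8 | dilithium aryloxide–enolate of 11 | [Li+].[Li+].C=C([O-])c1c([O-])cc(O[Si](C)(C)C(C)(C)C)cc1O[Si](C)(C)C(C)(C)C
F13 | step 8 | lithium 3,5-bis(tert-butyldimethylsilyloxy)-2-[1-(tert-butyldimethylsilyloxy)vinyl]phenoxide | [Li+].C=C(O[Si](C)(C)C(C)(C)C)c1c([O-])cc(O[Si](C)(C)C(C)(C)C)cc1O[Si](C)(C)C(C)(C)C
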